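Which of these flasks ends with the most target, and what fraction of the charge does each hold?

the same everywhere: starting material 0.50 mM; reagent 2.00 equiv; time 12 min
- summer: temperature 100 °C
- dusk: at 85 °C until 6.0 min, from then on at 100 °C
- midnight: temperature 85 °C

    starting material + reagent + target → 2 target (k1 = 56000 M⁻² s⁻¹, Ea1 = 13.0 kJ mol⁻¹)
    target ⇌ isomer of the product (K2 = 1.0, k2 = 0.096 s⁻¹, Ea2 = 106 kJ mol⁻¹, ΔH2 = −2.00 kJ mol⁻¹)
    starting material ⇌ dormant form (K3 = 0.55, k3 = 0.015 s⁻¹, Ea3 = 93.0 kJ mol⁻¹, ΔH3 = −37.0 kJ mol⁻¹)
    starting material + reagent → target (k4 = 0.019 M⁻¹ s⁻¹, Ea4 = 63.0 kJ mol⁻¹)
    (constants at 100 °C)

- the flask with the highest amount of target, in percent of the starting material charged ("all alike" if they lie within 1.5 percentage points) (summer / dusk / midnight / all alike)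
- final target, as a percentage of the starting material charged, in summer
- final target, as a percentage of the starting material charged, in dusk
- final target, as a percentage of the starting material charged, in midnight

- constants are those at 100 °C; use the activation energies and enthalpies for any other temperature

How does target first appear? In summer the reckoning takes a free fraction of 0.645 of the unconverted material, from the balance of starting material and dormant form. Through step 4, with the reagent at its full charge, that free fraction seeds 7.35 × 10⁻⁴ min⁻¹ of the charge.

How fast does the seed multiply? This is an autocatalysis. The doubling time, the time in which the pool of target and isomer doubles while little has been converted, is ln(2) divided by the product of the step 1 constant, free starting material, reagent and target's share of that pool: 1.28 min. Target and isomer balance with a half-life of 0.0602 min, far below the doubling time, so target is half of their pool. Starting material and dormant form balance with a half-life of 0.273 min, also shorter than the doubling time, so the reckoning keeps the free fraction through the growth.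

How many doublings fit? Summer has 9.38. The seed counts as a starting pool of 0.00136 of the charge, and doubling multiplies that to 0.906. The reckoning reads this as the ratio of pool to unconverted material and sets aside the fall in reagent. The pool is then 47.5% of the charge, and target in summer 23.8%.

At the lower temperature step 1 is 1.2 times slower and the dormant constant rises to 0.906, so the doubling time lengthens to 1.87 min. Midnight then has 6.40 doublings and dusk 7.89, fewer than summer's and more than midnight's. The reckoning therefore orders them summer, dusk, midnight.

The forecast names summer, with 22% in summer, 14.5% in dusk and 8% in midnight, a summer value lower than the reckoning's. Its grounds: “The hotter flask therefore wins through faster seeding and less dormancy”.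

The simulation gives summer as highest, with 23.7% in summer, 15.1% in dusk and 8.37% in midnight. These are points along one rise: after 120 min the three hold 50.0%, 50.0% and 49.3%. Summer with 0.12 mM of starting material, at the same equivalents, has a doubling time of 22.2 min, so 0.540 of a doubling fits. Its seed of 1.77 × 10⁻⁴ min⁻¹ then reckons to 0.128% target, and that flask ends at 0.133%.

All constants were chosen freely; the result is computed.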